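**Retrosynthetic overview**

1. The target is two identical 7-acetyl-3,6,8-trihydroxy-4,4-dimethylnaphthalen-1(4H)-one halves joined by a CH2 between C2 and C2'; the last step only removes four O-methyl and two O-silyl groups.
2. Key disconnection, both halves in one operation: each cyclohexenone ring (C1, C2, C3, C4, C4a, C8a) is cut at C1–C2 and C3–C4. This gives two molecules of 4-acetyl-3,5-dimethoxy-8,8-dimethylbenzocyclobutenone and one 1,5-bis(silyloxy)penta-1,4-diyne.
3. Enabling feature: the array C1(=O)–C8a–C4a–C4(CH3)2 is the ring-opened (o-quinoid vinylketene) form of an 8,8-dimethylbenzocyclobutenone, and C2=C3–OH is a masked ynol. C4 is quaternary, so the [4+2] adduct cannot aromatise, and the C2–CH2–C2' methylene makes the two ynol units the two ends of one skipped diyne.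
4. The benzocyclobutenone should come from 1-bromo-3,5-dimethoxybenzene by aryne–ketene acetal [2+2] cycloaddition, lithiation/acetylation between the two OMe groups and ketal hydrolysis; the diyne from propargyl–alkynyl coupling, acetylide oxidation and O-silylation.
5. Ring order: benzene ring (purchased) → four-membered ring (step 1) → both cyclohexenone rings together (step 6), the four-membered rings being consumed.

Key step: step 6

Remark: the target has no stereocentre and is drawn and made as its bis-enol (3-hydroxy-enone) tautomer; ketene acetal 2 is taken as a purchasable reagent.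

**Route**

Step 1
Reactants: 1 1-bromo-3,5-dimethoxybenzene; 2 1,1-dimethoxy-2-methylprop-1-ene
Product: 4 2,4,8,8-tetramethoxy-7,7-dimethylbicyclo[4.2.0]octa-1,3,5-triene (the dimethyl ketal of 3,5-dimethoxy-8,8-dimethylbenzocyclobutenone), via 3,5-dimethoxybenzyne 3 (not isolated)
Conditions: NaNH2 (2.5 equiv), 2 (3 equiv), THF, reflux
Reagents that add atoms: none
Why: NaNH2 eliminates HBr from 1 to aryne 3, the nucleophilic CMe2 carbon of 2 adds to the aryne carbon remote from the neighbouring OMe group, and the resulting aryl anion (ortho to OMe) closes onto the dialkoxycarbenium carbon, so the ketal carbon should end up ortho to OMe (aryne–ketene acetal [2+2] cycloaddition).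

Step 2
Reactants: 4 2,4,8,8-tetramethoxy-7,7-dimethylbicyclo[4.2.0]octa-1,3,5-triene
Product: 6 1-(2,4,8,8-tetramethoxy-7,7-dimethylbicyclo[4.2.0]octa-1,3,5-trien-3-yl)ethan-1-one, via aryllithium 5 (not isolated)
Conditions: n-BuLi, TMEDA, THF, 0 °C; then MeC(O)N(OMe)Me, −78 → 0 °C; aq. NH4Cl
Reagents that add atoms: N-methoxy-N-methylacetamide, CC(=O)N(C)OC
Why: directed ortho-metalation should take place at the only C–H flanked by two OMe groups, and the aryllithium is acylated through a chelated tetrahedral adduct that prevents over-addition (Weinreb ketone synthesis).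

Step 3
Reactants: 6 1-(2,4,8,8-tetramethoxy-7,7-dimethylbicyclo[4.2.0]octa-1,3,5-trien-3-yl)ethan-1-one
Product: 7 4-acetyl-3,5-dimethoxy-8,8-dimethylbicyclo[4.2.0]octa-1,3,5-trien-7-one
Conditions: 1 M HCl, THF, 25 °C
Reagents that add atoms: water, O
Why: acid-catalysed ketal hydrolysis should release the strained ketone cleanly, since C8 carries no hydrogen and the ring ketone therefore cannot enolise or undergo aldol chemistry.

Step 4
Reactants: 8 3-bromoprop-1-yne (propargyl bromide); 9 ethynylmagnesium bromide (HC≡CMgBr, THF solution)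
Product: 10 penta-1,4-diyne (kept and used as a cold distilled THF solution)
Conditions: CuCl (5 mol %), THF, 0 → 25 °C
Reagents that add atoms: none
Why: copper-catalysed substitution of a propargylic bromide by an alkynyl Grignard reagent is the standard entry to skipped 1,4-diynes.

Step 5
Reactants: 10 penta-1,4-diyne
Product: 13 1,5-bis(triisopropylsilyloxy)penta-1,4-diyne, via 1,5-dilithiopenta-1,4-diyne 11 (not isolated), via dilithium penta-1,4-diyne-1,5-diolate 12 (not isolated)
Conditions: n-BuLi (2.05 equiv), THF, −78 °C; t-BuOOLi (from t-BuOOH, LiN(SiMe3)2), −78 → 0 °C; TIPSOTf, −78 → 0 °C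
Reagents that add atoms: lithium tert-butyl peroxide, [Li+].[O-]OC(C)(C)C; triisopropylsilyl trifluoromethanesulfonate, CC(C)[Si](C(C)C)(C(C)C)OS(=O)(=O)C(F)(F)F
Why: the two acetylenic C–H bonds are lithiated kinetically, each acetylide carbon takes up electrophilic oxygen from t-BuOOLi to give a lithium ynolate, and the hard ynolate oxygens are silylated by TIPSOTf (acetylide oxidation to ynolate followed by O-silylation, the established route to 1-siloxyalkynes).

Step 6
Reactants: 7 4-acetyl-3,5-dimethoxy-8,8-dimethylbicyclo[4.2.0]octa-1,3,5-trien-7-one (two molecules); 13 1,5-bis(triisopropylsilyloxy)penta-1,4-diyne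
Product: 16 2,2'-methylenebis[7-acetyl-6,8-dimethoxy-4,4-dimethyl-3-(triisopropylsilyloxy)naphthalen-1(4H)-one], via o-quinoid vinylketene 14 (not isolated), via mono-adduct 15 (not isolated)
Conditions: hν (365 nm LED), 7 (2.6 equiv), 13 (0.3 M), degassed PhMe, 20 °C
Reagents that add atoms: none
Why: Proposed new method: light opens the cyclobutenone of 7 by electrocyclic cleavage of the C7–C8 bond to the o-quinoid vinylketene 14, whose electrophilic ketene carbon is attacked by the nucleophilic β-carbon of a siloxyalkyne unit while the siloxy-bearing carbon bonds to the CMe2 terminus, a [4+2] cycloaddition driven by loss of four-ring strain and return of the benzene ring; the closest known reaction types are the [4+2] capture of benzocyclobutenone-derived o-quinoid ketenes by 2π partners and the union of vinylketenes with siloxyalkynes in the Danheiser benzannulation. Each of the two new six-membered rings is closed by an intermolecular [4+2] cycloaddition, the first on 13 to give 15 and the second on the remaining siloxyalkyne of 15, and if bond formation is stepwise the second bond closes the zwitterion in a 6-endo-dig mode. No stereocentre is formed, because C4 of each ring carries two methyl groups. The step needs periselectivity for [4+2] over [2+2] at the ketene C=C, which the substrate secures because only the [4+2] mode restores aromaticity, and regioselectivity, which is secured by the matched polarisation of siloxyalkyne and ketene. It also needs trapping to outrun the 1,5-hydrogen shift from the inner methyl group of 14 to the ketene carbon, which is why the diyne is used concentrated and 7 in excess, untrapped 14 closing back to 7. The quaternary C8 of 7 keeps the adduct from tautomerising to a naphthol, so the 4,4-dimethylnaphthalen-1(4H)-one should be delivered directly at the right oxidation level.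

Step 7
Reactants: 16 2,2'-methylenebis[7-acetyl-6,8-dimethoxy-4,4-dimethyl-3-(triisopropylsilyloxy)naphthalen-1(4H)-one]
Product: 17 2,2'-methylenebis(7-acetyl-3,6,8-trihydroxy-4,4-dimethylnaphthalen-1(4H)-one) (target)
Conditions: BBr3 (12 equiv), CH2Cl2, −78 → 25 °C; then H2O
Reagents that add atoms: none
Why: BBr3 should cleave the four aryl methyl ethers, each of which is ortho to a carbonyl group that assists by chelation, together with the two silyl enol ethers, and aqueous work-up hydrolyses the boron aryloxides and enolates to the bis-enol target (Lewis acid ether cleavage).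

**Compound list**

1 | 1-bromo-3,5-dimethoxybenzene | COc1cc(Br)cc(OC)c1 | starting material
2 | 1,1-dimethoxy-2-methylprop-1-ene | COC(OC)=C(C)C | starting material
3 | 3,5-dimethoxybenzyne (1,2-didehydro-3,5-dimethoxybenzene) | COC1=CC(OC)=CC#C1 | intermediate
4 | 2,4,8,8-tetramethoxy-7,7-dimethylbicyclo[4.2.0]octa-1,3,5-triene | COc1cc(OC)c2c(c1)C(C)(C)C2(OC)OC | intermediate
5 | (3-lithio) derivative of 4, lithium on the carbon between the two aryl OMe groups | [Li]c1c(OC)cc2c(c1OC)C(OC)(OC)C2(C)C | intermediate
6 | 1-(2,4,8,8-tetramethoxy-7,7-dimethylbicyclo[4.2.0]octa-1,3,5-trien-3-yl)ethan-1-one | CC(=O)c1c(OC)cc2c(c1OC)C(OC)(OC)C2(C)C | intermediate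
7 | 4-acetyl-3,5-dimethoxy-8,8-dimethylbicyclo[4.2.0]octa-1,3,5-trien-7-one | CC(=O)c1c(OC)cc2c(c1OC)C(=O)C2(C)C | intermediate
8 | 3-bromoprop-1-yne | C#CCBr | starting material
9 | ethynylmagnesium bromide | C#C[Mg]Br | starting material
10 | penta-1,4-diyne | C#CCC#C | intermediate
11 | 1,5-dilithiopenta-1,4-diyne | [Li]C#CCC#C[Li] | intermediate
12 | dilithium penta-1,4-diyne-1,5-diolate (bis-ynolate) | [Li]OC#CCC#CO[Li] | intermediate
13 | 1,5-bis(triisopropylsilyloxy)penta-1,4-diyne | CC(C)[Si](C(C)C)(C(C)C)OC#CCC#CO[Si](C(C)C)(C(C)C)C(C)C | intermediate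
14 | [3-acetyl-2,4-dimethoxy-6-(propan-2-ylidene)cyclohexa-2,4-dien-1-ylidene]methanone (o-quinoid vinylketene) | CC(=O)C1=C(OC)C(=C=O)C(=C(C)C)C=C1OC | intermediate
15 | 7-acetyl-6,8-dimethoxy-4,4-dimethyl-3-(triisopropylsilyloxy)-2-[3-(triisopropylsilyloxy)prop-2-yn-1-yl]naphthalen-1(4H)-one | CC(=O)c1c(OC)cc2c(c1OC)C(=O)C(CC#CO[Si](C(C)C)(C(C)C)C(C)C)=C(O[Si](C(C)C)(C(C)C)C(C)C)C2(C)C | intermediate
16 | 2,2'-methylenebis[7-acetyl-6,8-dimethoxy-4,4-dimethyl-3-(triisopropylsilyloxy)naphthalen-1(4H)-one] | CC(=O)c1c(OC)cc2c(c1OC)C(=O)C(CC1=C(O[Si](C(C)C)(C(C)C)C(C)C)C(C)(C)c3cc(OC)c(C(C)=O)c(OC)c3C1=O)=C(O[Si](C(C)C)(C(C)C)C(C)C)C2(C)C | intermediate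
17 | 2,2'-methylenebis(7-acetyl-3,6,8-trihydroxy-4,4-dimethylnaphthalen-1(4H)-one) | CC(=O)c1c(O)cc2c(c1O)C(=O)C(CC1=C(O)C(C)(C)c3cc(O)c(C(C)=O)c(O)c3C1=O)=C(O)C2(C)C | target

**Count**

Total steps: 7. Longest linear sequence: 5 steps (steps 1, 2, 3, 6, 7); the diyne branch (steps 4, 5) joins at step 6.

**Steps most likely to fail, with fallbacks**

Step 6 (proposed new method). The bimolecular capture of the ring-opened ketene may lose to the intramolecular 1,5-hydrogen shift from the inner methyl group, the adduct chromophore may undergo secondary photoreactions, or the sequence may stall after the first cycloaddition. The fallback uses known chemistry only, sets out from 1 and comes back at 17.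
- 1 is lithiated between the OMe groups with LiN(i-Pr)2 (THF, −78 °C) and acylated with N-methoxy-N-methylacetamide to 1-(4-bromo-2,6-dimethoxyphenyl)ethan-1-one F1.
- Palladium-catalysed α-arylation of 1-methoxy-2-methyl-1-(trimethylsilyloxy)prop-1-ene with F1 (Pd(dba)2, P(t-Bu)3, ZnF2, DMF, 80 °C; tolerant of the enolisable ketone) should give methyl 2-(4-acetyl-3,5-dimethoxyphenyl)-2-methylpropanoate F2.
- Saponification (LiOH, THF/MeOH/H2O) gives 2-(4-acetyl-3,5-dimethoxyphenyl)-2-methylpropanoic acid F3.
- Activation with carbonyldiimidazole and acylation of KO2CCH2CO2Et/MgCl2/Et3N gives ethyl 4-(4-acetyl-3,5-dimethoxyphenyl)-4-methyl-3-oxopentanoate F4.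
- Intramolecular Friedel–Crafts acylation (P2O5 in MeSO3H, 25–50 °C; either ortho position gives the same product) closes the ring to 7-acetyl-3-hydroxy-6,8-dimethoxy-4,4-dimethylnaphthalen-1(4H)-one F5.
- Two molecules of F5 are joined at C2 with aqueous formaldehyde (cat. piperidine, EtOH; Knoevenagel condensation then Michael addition) to 2,2'-methylenebis(7-acetyl-3-hydroxy-6,8-dimethoxy-4,4-dimethylnaphthalen-1(4H)-one) F6.
- BBr3 as in step 7 converts F6 into 17.

Step 5. Base-induced propargyl–allenyl isomerisation of the skipped diyne or incomplete double oxygen transfer may prevent access to the bis(siloxyalkyne). The fallback sets out from 7 and comes back at 17; it keeps the cycloaddition but moves formation of the C2–CH2–C2' link to a later condensation. 7 is irradiated as in step 6 with purchasable ethoxyethyne to give 7-acetyl-3-ethoxy-6,8-dimethoxy-4,4-dimethylnaphthalen-1(4H)-one F7. Hydrolysis of the vinylogous ester (1 M HCl, THF) gives the dione F5, formaldehyde condensation gives F6 as above, and BBr3 gives 17.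

Step 1. Addition of amide to the aryne, slow capture by the tetrasubstituted ketene acetal, or erosion of regioselectivity may defeat the cycloaddition. The fallback builds the four-membered ring by C–H acylation instead, sets out from 1 and comes back at 4.
- Palladium-catalysed α-arylation of 2-methylpropanal with 1 (Pd(OAc)2, rac-BINAP, Cs2CO3, dioxane, 80 °C) gives 2-(3,5-dimethoxyphenyl)-2-methylpropanal F8.
- Bromination ortho to the alkyl group and para to OMe (N-bromosuccinimide, MeCN, 0 °C) gives 2-(2-bromo-3,5-dimethoxyphenyl)-2-methylpropanal F9; this site selectivity is itself uncertain next to the bulky side chain.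
- Palladium-catalysed intramolecular acylation of the aryl bromide by the aldehyde C–H bond (Pd(OAc)2, rac-BINAP, Cs2CO3, dioxane, 110 °C) gives 3,5-dimethoxy-8,8-dimethylbicyclo[4.2.0]octa-1,3,5-trien-7-one F10.
- Ketalisation (HC(OMe)3, MeOH, cat. TsOH) gives 4.

Further compounds
F1 | step 6 | 1-(4-bromo-2,6-dimethoxyphenyl)ethan-1-one | CC(=O)c1c(OC)cc(Br)cc1OC
F2 | step 6 | methyl 2-(4-acetyl-3,5-dimethoxyphenyl)-2-methylpropanoate | COC(=O)C(C)(C)c1cc(OC)c(C(C)=O)c(OC)c1
F3 | step 6 | 2-(4-acetyl-3,5-dimethoxyphenyl)-2-methylpropanoic acid | CC(=O)c1c(OC)cc(C(C)(C)C(=O)O)cc1OC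
F4 | step 6 | ethyl 4-(4-acetyl-3,5-dimethoxyphenyl)-4-methyl-3-oxopentanoate | CCOC(=O)CC(=O)C(C)(C)c1cc(OC)c(C(C)=O)c(OC)c1
F5 | step 6 | 7-acetyl-3-hydroxy-6,8-dimethoxy-4,4-dimethylnaphthalen-1(4H)-one | CC(=O)c1c(OC)cc2c(c1OC)C(=O)C=C(O)C2(C)C
F6 | step 6 | 2,2'-methylenebis(7-acetyl-3-hydroxy-6,8-dimethoxy-4,4-dimethylnaphthalen-1(4H)-one) | CC(=O)c1c(OC)cc2c(c1OC)C(=O)C(CC1=C(O)C(C)(C)c3cc(OC)c(C(C)=O)c(OC)c3C1=O)=C(O)C2(C)C
F7 | step 5 | 7-acetyl-3-ethoxy-6,8-dimethoxy-4,4-dimethylnaphthalen-1(4H)-one | CC(=O)c1c(OC)cc2c(c1OC)C(=O)C=C(OCC)C2(C)C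
F8 | step 1 | 2-(3,5-dimethoxyphenyl)-2-methylpropanal | COc1cc(OC)cc(C(C)(C)C=O)c1
F9 | step 1 | 2-(2-bromo-3,5-dimethoxyphenyl)-2-methylpropanal | COc1cc(OC)c(Br)c(C(C)(C)C=O)c1
F10 | step 1 | 3,5-dimethoxy-8,8-dimethylbicyclo[4.2.0]octa-1,3,5-trien-7-one | COc1cc(OC)c2c(c1)C(C)(C)C2=O
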